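(The readings were generated by integration with made-up constants; noise was put on by code.)

Time is what the four new flasks share: noon, dawn, summer and winter each stand for 12 h and differ in their charge of substrate.

in all of them: enzyme 20 µM
- beta: substrate 0.013 M; run made earlier
- theta: substrate 0.38 M; run made earlier
- noon: substrate 0.020 M; time 12 h
- dawn: substrate 0.060 M; time 12 h
- summer: substrate 0.20 M; time 12 h
- winter: substrate 0.60 M; time 12 h

- beta (time / h: product / %): 2.00: 33.0; 4.00: 51.0; 6.00: 64.3; 8.00: 72.4
- theta (time / h: product / %): 0.667: 2.1; 1.50: 3.4; 4.00: 11.0; 8.00: 17.2

(standard deviation of a reading: 1 percentage point)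

- candidate steps: substrate + enzyme -> product + enzyme; 2 enzyme <-> resting dimer
- "hardly changes" means that all values lie within two and a half points (for a concentration: within two and a half percent of the largest)

1. [product] at the end for noon, dawn, summer, winter, in this order
2. how that number moves from the first to the last of them (rises all the way / rises, then falls / falls all the way / hardly changes / falls, then rises)

Two times are held against each other: that window and the time the substrate itself needs. The candidate steps turn substrate into product, so the beta reading at 8.00 h gives 6.21 h as the clearing time τ, the elapsed time divided by the natural log of the charge over the substrate left. This is the inverse of an average pseudo-first-order constant. The theta reading at 8.00 h gives 42.4 h. Both are readings and carry their scatter. Beta's τ is shorter than the window, and theta's is longer.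

The share converted is one minus exp(−t/τ), so at one time a fall in [product] between two charges needs τ to grow by a larger factor than the charge does. From beta to theta, τ grows 6.83 times, less than the charge's 29.2 times. Winter's charge is 1.58 times theta's and lies beyond both runs, so the test is unread there. The reckoning here commits to noon, with beta's τ, near 0.0171 M, more than the forecast's value.

The forecast gives 0.0165 M, 0.042 M, 0.074 M and 0.088 M, so rises all the way, with the remark “Substrate inhibition is not evident”.

The flasks give 0.0162 M, 0.0468 M, 0.111 M and 0.0699 M: rises, then falls, turning at 0.24 M.

    substrate + enzyme → product + enzyme, rate k1*[substrate]*[enzyme]/(1 + ([substrate]/Km1) + ([substrate]/Ksi1)^2) (0.321 M, 0.169 M, k = 11700 L mol⁻¹ h⁻¹)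
    2 enzyme ⇌ resting dimer (K = 1.40 × 10⁶ L mol⁻¹, k = 3120 L mol⁻¹ h⁻¹)

Winter ends with 88.4 % of its substrate left. Summer's τ is 14.7 h and winter's is 96.9 h, which is 6.59 times summer's, a larger factor than the charge's 3.00. Noon's τ is 7.20 h, and dawn's is 1.10 times noon's, against a charge 3.00 times noon's.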